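## Structural features

Ainsliadimer B is a C30 dimer of two guaianolides. Half B (primed) is a 3'-oxo-dehydrocostus-lactone-type 5–7–5 tricycle; half A (unprimed) is a cyclopentenone (C1=C2, C3=O, C4 bearing the hydroxymethyl carbon C15) fused through C1–C5 to a cycloheptane that carries a tertiary hydroxyl at C10 and a trans-fused α-methylene-γ-lactone at C6–C7. The halves are joined by a cyclohexene (C1, C2, C4', C15', C14, C10) that shares C1=C2 with the cyclopentenone, C1–C10 with the seven-membered ring and the spiro carbon C4' with the cyclopentanone of half B, so C2–C4' and C14–C15' are the inter-unit bonds. There are ten stereocentres: the contiguous run C4–C5–C6–C7 and the carbinol C10 in half A, and the quaternary spiro centre C4' next to C5', followed by C6', C7' and C1', in half B. The C10 hydroxyl and the C3' carbonyl sit on the same face of the cyclohexene, and C15 is trans to C6 on the cyclopentenone. Fragile groups are the two α-methylene lactones (Michael acceptors), the β-hydroxy ketone C15–C4–C3 (retro-oxa-Michael), the non-enolisable 1,3-dicarbonyl around C4' (retro-Claisen) and the exocyclic C10'=C14' olefin. The real difficulty is the spiro centre C4' with a tertiary C10 oxygen cis to C3', next to a fully substituted C1=C2 enone, in a molecule whose second ketone (C3') is kinetically the more acidic. The stereocentres C5, C6, C7 and C1', C5', C6', C7' are exactly those of dehydrocostus lactone, which suggests taking both halves from it. The key step exploits ring A: carbonyl C3 lies between vinylic C2 and C4, which carries only C15, so the cyclopentenone is the 1,4-diene C2=C1–C5–C4=C15 plus one carbon from CO.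

## Logic of the disconnections

**23 ⇒ 22 ⇒ 21.** The O–Si bond at C10 and the C15–O bond (with C4–H) are cut. The β-hydroxy ketone is retro-Michael-labile and is therefore made last. 21 has no C4 stereocentre and carries the exocyclic methylene that the ring-forming step delivers. The forward hydration must choose C15 of the cross-conjugated dienone over two lactone methylenes and leave C4 in its thermodynamic configuration.

**21 ⇒ 19 + 20.** C2–C3 and C3–C4 are cut, which removes ring A and returns C3 to carbon monoxide. One ring and two bonds disappear and no stereocentre is involved. The forward step needs C2 as a vinyl electrophile held cis to the C5 vinyl group, CO insertion ahead of olefin insertion, and a masked C10 oxygen.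

**19 ⇒ 16.** The C2–O(sulfonyl) bond is cut, leading back to a ketone that can enolise only toward C1 because C4' is quaternary. The gain is an ordinary ketone. The demand is regioselection against the C3' ketone, met by parking its enolate as a silyl enol ether (17, 18), and survival of the β-silyloxy group.

**16 ⇒ 15 ⇒ 14 ⇒ 13 ⇒ 12 ⇒ 11.** The C10–O bond is cut and the C1=C10 olefin restored. The aldol pattern C2(=O)–C1–C10(O) is traced to the α,β-epoxy ketone 14 and on to the allylic silyl ether 11. The C10 stereocentre is exchanged for a planar tetrasubstituted olefin, which is the direct cycloaddition product. The epoxidation must pick C1=C10 among six olefins and the face of the C3' carbonyl, and the reductive opening must touch only the epoxy ketone.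

**11 ⇒ 10 + 3.** C2–C4' and C14–C15' are cut (Diels–Alder retron, cyclohexene with C1=C10). The dimer falls into two fragments of equal size and the spiro centre is traced to an exocyclic enone. The forward step needs C14 to bond to C15', attack on the α face of 3, and preference for the enone over the lactone methylenes.

**10 ⇒ 9 ⇒ 7 ⇒ 6 ⇒ 5 ⇒ 3.** Read backwards, C3 is re-inserted between C2 and C4: 10 is the enol ether of 9, 9 comes from 7 by loss of the C3 carboxyl and the C15 sulfonyl group, 7 from 6 by cleaving C2–C3 of an α-ketol, 6 and 5 from 3 by C15–S and C2–O bond formation. 9 is 3 minus C3, so fragment A becomes the same compound as the dienophile, and C5, C6 and C7 are inherited. The excision must cut both bonds to C3, leave C4=C15 as a vinyl group and tolerate the methylene lactone.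

**3 ⇒ 2 ⇒ 1.** The C3 oxygen is removed, leading to the commercial lactone 1. The forward step needs allylic oxidation at C3.

## Other disconnections considered

**Alternative 1:** The cut is C6'–C7' and C9'–C10' of the primed cycloheptane. In the forward step the oxyallyl cation from A2 (Zn–Cu couple) adds across the α-carbons of furan A1 in a dearomative (4+3) cycloaddition, giving A3 after reductive removal of the remaining bromines.
- In its favour: two C–C bonds and the seven-membered ring from cheap achiral materials, no transition metal and no CO, and a bridge that fixes the cis relation of the C6' and C10' oxygen termini.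
- Against it here: A3 is racemic unless an asymmetric variant is added. It still lacks the lactone carbons, needs the C8' ketone removed, the bridge opened, the methyl turned into the exocyclic methylene and the C1'=C5' olefin reduced cis. None of this touches the spiro centre, C10 or ring A.
- Comparison: structurally it rebuilds the half that 3 supplies in two steps. Mechanistically the cycloaddition is at least as robust as the carbonylative cyclisation 19 → 21 and is its equal in bonds and rings formed; it is the better on stereocentres set (two against none) and on independence from a natural supply. On step economy it is far worse.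

**Alternative 2:** The cut is C1'–C10'. In the forward step Ni(cod)2 and triethylamine convert the vinyl bromide A4 into a vinylnickel that adds to C1' of the spiro cyclopentenone, giving A5.
- In its favour: the primed seven-membered ring closes with the exocyclic methylene in place and C1' is set by the tether. C15 already carries its oxygen, so no sensitive methylene dienone has to be hydrated at the end; on that point it is better than the chosen plan.
- Against it here: half B must be built open-chain with C5', C6', C7' and the spiro centre under reagent control. Ring A must already exist, so half A is made de novo as well. Stoichiometric nickel is needed, and a second enone and a free tertiary alcohol are present. Desilylation and lactone oxidation follow.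
- Comparison: it forms one ring like the chosen step (equal), one bond instead of two, and one stereocentre instead of none. A seven-membered closure by conjugate addition is slower than the 5-exo acylpalladation. It gives up the chiral pool for both halves and would be much longer than the 17 steps to 23.

**Alternative 3:** The cut is C1–C5. In the forward step Sc(OTf)3 triggers the polarised Nazarov cyclisation of the alkylidene β-keto ester A6 to A7.
- In its favour: it builds the same ring as the chosen step with a catalytic Lewis acid and no CO, sets C4 and C5 trans in the step, and brings C15 at the ester level, so the hydration is avoided. It is the equal of the chosen step in delivering the tetrasubstituted C1=C2 enone directly and the better on stereocentres and on the endgame.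
- Against it here: only one C–C bond is formed. The seven-membered ring and the lactone of half A remain to be built afterwards beside an enone and a methylene lactone. C5 depends on remote torquoselectivity, whereas in 9 it is inherited. The tertiary allylic acetate can ionise under the Lewis acid, and the ester must later be reduced beside three ketones and a lactone.
- Comparison: structurally equal on the ring made, mechanistically simpler to run, but the cyclised product is still many steps from 23, whereas 21 is two steps away.

Key step: step 15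

## Remarks on the chemistry (assumptions)

- The lactones are five-membered γ-lactones fused to seven-membered carbocycles; a "seven-membered lactone ring" is read in that sense.
- In the final hydration it is the hydroxymethyl group, not the incoming hydrogen, that ends trans to C6 (H-4 cis to C6, trans to H-5), as the target string requires.
- The strings of 19, 21 and 23 agree with each other at every stereocentre and are used unchanged.
- Both halves are taken from dehydrocostus lactone; the C5 vinyl group is the original C4=C15 unit, so vinylmagnesium bromide is not needed.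
- The transient centres C3 (in 2), C2 (5, 6, 11–13), C4 (6–8) and C1 (15–17) are drawn as the expected epimer; either epimer serves.

## Route

Step 1
Reactants: 1 dehydrocostus lactone
Product: 2 3α-hydroxydehydrocostus lactone (3-epizaluzanin C)
Conditions: SeO2 (0.5 equiv), t-BuOOH, CH2Cl2, 0 °C → rt
Reagents that add atoms: selenium dioxide, O=[Se]=O; tert-butyl hydroperoxide, CC(C)(C)OO
Why: Riley allylic oxidation (ene reaction at C4=C15, then [2,3]-shift) should hydroxylate the ring methylene C3, the conjugated C11=C13 olefin being inert; the hydroxyl is expected on the α face and its configuration is erased in step 2.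

Step 2
Reactants: 2 3α-hydroxydehydrocostus lactone
Product: 3 dehydrozaluzanin C (3-oxo-dehydrocostus lactone)
Conditions: Dess–Martin periodinane, NaHCO3, CH2Cl2, 0 °C → rt
Reagents that add atoms: none
Why: Dess–Martin oxidation of the secondary allylic alcohol under neutral conditions should give the exocyclic enone without olefin migration; no stereocentre is formed.

Step 3
Reactants: 3 dehydrozaluzanin C
Product: 5 2α-hydroxydehydrozaluzanin C, via trimethylsilyl dienol ether 4 (not isolated)
Conditions: Me3SiOTf, Et3N, CH2Cl2, −78 → 0 °C; dimethyldioxirane, acetone, −78 °C; citric acid, MeOH, 0 °C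
Reagents that add atoms: dimethyldioxirane, CC1(C)OO1
Why: Rubottom oxidation: the ketone can enolise only toward C2 (C4 is sp2), and the enol ether bond of the 2-silyloxy diene is the most electron-rich olefin, so the dioxirane should oxidise it selectively at low temperature. Oxygen is expected on the convex α face; C2 is destroyed in step 5.

Step 4
Reactants: 5 2α-hydroxydehydrozaluzanin C
Product: 6 2α-hydroxy-15-(phenylsulfonyl)-4,15-dihydrodehydrozaluzanin C (4β-H)
Conditions: PhSO2Na, AcOH, THF/EtOH, 0 °C → rt
Reagents that add atoms: sodium benzenesulfinate, [Na+].[O-]S(=O)c1ccccc1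
Why: Sulfa-Michael addition of the sulfinate to the ketone-activated exocyclic methylene, which is more electrophilic than the ester-activated C11=C13; it places a radical leaving group on C15. C4 should protonate with the side chain trans to C6, but this centre is lost in step 6.

Step 5
Reactants: 6 the sulfonyl α-ketol
Product: 7 seco acid-aldehyde (C1 formyl; C5 bearing CH(CO2H)CH2SO2Ph)
Conditions: NaIO4, THF/H2O (pH 7 buffer), rt
Reagents that add atoms: sodium periodate, [Na+].[O-]I(=O)(=O)=O
Why: Malaprade-type periodate cleavage of the α-ketol cuts C2–C3, giving the C2 aldehyde and the C3 carboxylic acid; sulfone, olefins and lactone are inert and the neutral buffer avoids retro-Michael loss of sulfinate.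

Step 6
Reactants: 7 seco acid-aldehyde
Product: 9 3-nor-2,3-seco aldehyde (C1 formyl; C5 vinyl; C10 methylene), via thiohydroxamate ester 8 (not isolated)
Conditions: 1-hydroxypyridine-2(1H)-thione, DCC, CH2Cl2, 0 °C, dark; hν (visible), PhH (0.01 M), 20 °C
Reagents that add atoms: none
Why: Barton decarboxylation: photolysis of the O-acyl thiohydroxamate and loss of CO2 give the C4 radical, which should expel the β-phenylsulfonyl radical to form the C4=C15 vinyl group, the sulfonyl radical carrying the chain through the thiocarbonyl group. High dilution keeps fragmentation ahead of thiopyridyl transfer; C5 is untouched.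

Step 7
Reactants: 9 3-nor-2,3-seco aldehyde
Product: 10 (E)-tert-butyldimethylsilyl dienol ether of 9
Conditions: t-BuMe2SiOTf, Et3N, CH2Cl2, −78 → 0 °C
Reagents that add atoms: tert-butyldimethylsilyl triflate, CC(C)(C)[Si](C)(C)OS(=O)(=O)C(F)(F)F
Why: Soft enolisation of the β,γ-unsaturated aldehyde removes the doubly activated H-1 and gives the 1-silyloxy diene C2=C1–C10=C14, held s-cis by the ring; the silyloxy group should take the outside position (trans to C10) to avoid the inside clash with C14.

Step 8
Reactants: 10 silyl dienol ether; 3 dehydrozaluzanin C (1.5 equiv)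
Product: 11 Diels–Alder adduct (spiro cyclohexene with C1=C10 olefin and 2α-silyloxy group cis to C5')
Conditions: toluene, BHT (cat.), 70 °C
Reagents that add atoms: none
Why: Normal-demand Diels–Alder reaction of the electron-rich diene with the exocyclic enone, the most electron-poor olefin present; the unsubstituted terminus C14 bonds to C15' and the oxygenated C2 to C4' (ortho rule). The diene should add to the α face of 3 (the side of H-5', away from the C6' oxygen), which sets C4'. s-cis-Locked exocyclic enones favour the exo mode, which lets the diene react anti to its C5 vinyl group and places the C2 silyloxy group cis to C5'.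

Step 9
Reactants: 11 Diels–Alder adduct
Product: 12 1β,10β-epoxide of 11
Conditions: mCPBA, NaHCO3, CH2Cl2, −20 °C
Reagents that add atoms: 3-chloroperbenzoic acid, OOC(=O)c1cccc(Cl)c1
Why: Prilezhaev epoxidation: the tetrasubstituted C1=C10 olefin is far more nucleophilic than the 1,1-disubstituted, monosubstituted and conjugated ones. The peracid should approach anti to the bulky allylic silyl ether and to the C5' side of the spiro ring, that is from the face of the C3' carbonyl, which sets the C10–O configuration of the target.

Step 10
Reactants: 12 epoxy silyl ether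
Product: 13 epoxy alcohol (2α-hydroxy)
Conditions: Bu4NF, AcOH (1:1), THF, 0 °C → rt
Reagents that add atoms: none
Why: Fluoride desilylation; the acetic acid buffer keeps the liberated alkoxide from epoxide migration and from adding to the methylene lactones.

Step 11
Reactants: 13 epoxy alcohol
Product: 14 α,β-epoxy ketone (C2 ketone)
Conditions: Dess–Martin periodinane, NaHCO3, CH2Cl2, 0 °C → rt
Reagents that add atoms: none
Why: Dess–Martin oxidation of the hindered secondary alcohol; it removes the auxiliary C2 stereocentre and activates the epoxide for reductive opening.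

Step 12
Reactants: 14 α,β-epoxy ketone
Product: 15 10β-hydroxy C2 ketone (1α-H)
Conditions: SmI2 (2.5 equiv), THF/MeOH, −78 °C
Reagents that add atoms: none
Why: SmI2 reduction of an α,β-epoxy ketone: ketyl formation, scission of the C1–O bond and a second electron give the samarium enolate and the C10 alkoxide, which methanol protonates to the aldol with the C10–O bond and its configuration intact. At −78 °C the unsaturated lactones and the isolated ketone should not be reduced; C1 is expected to protonate anti to the alkoxide and is lost in step 14.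

Step 13
Reactants: 15 10β-hydroxy C2 ketone
Product: 16 10-O-triethylsilyl C2 ketone
Conditions: Et3SiOTf, 2,6-lutidine, CH2Cl2, −78 °C
Reagents that add atoms: triethylsilyl triflate, CC[Si](CC)(CC)OS(=O)(=O)C(F)(F)F
Why: Silyl triflate silylation of the tertiary alcohol; it blocks retro-aldol opening and the later capture of the acylpalladium.

Step 14
Reactants: 16 10-O-triethylsilyl C2 ketone
Product: 19 C2 enol triflate (10-O-triethylsilyl; key-step precursor), via C3' trimethylsilyl enol ether 17 (not isolated), via C2 triflate C3' silyl enol ether 18 (not isolated)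
Conditions: KN(SiMe3)2 (1.05 equiv), THF, −78 °C, then Me3SiCl; KN(SiMe3)2 (1.5 equiv), PhNTf2, −78 → −40 °C; aq. NH4Cl, then 0.5 M HCl, THF, 0 °C
Reagents that add atoms: N-phenyl-bis(trifluoromethanesulfonimide), O=S(=O)(N(c1ccccc1)S(=O)(=O)C(F)(F)F)C(F)(F)F
Why: Kinetic deprotonation first removes the unhindered C2' proton of the cyclopentanone, and this enolate is parked as its trimethylsilyl enol ether. The second charge of base can then enolise only the C2 ketone toward C1 (C4' is quaternary), and the potassium enolate is O-sulfonylated. Brief acid work-up should hydrolyse the labile silyl enol ether back to the C3' ketone while the tertiary triethylsilyl ether and the triflate persist.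

Step 15
Reactants: 19 C2 enol triflate; 20 carbon monoxide
Product: 21 cross-conjugated 4(15)-methylene dienone dimer (10-O-triethylsilyl)
Conditions: Pd(PPh3)4 (10 mol%), CO (10 atm), i-Pr2NEt, LiCl, MeCN/THF, 65 °C
Reagents that add atoms: none
Why: Zerovalent palladium inserts into the C2–O bond of the triflate, CO inserts to give the C3 acylpalladium, this adds across the C5 vinyl group with the acyl carbon bonding to C4, and the primary C15 alkylpalladium, whose only β-hydrogen is H-4, undergoes β-hydride elimination to the exocyclic methylene while the amine regenerates the catalyst. The closest known reaction type is the palladium-catalysed carbonylative cyclisation (acylpalladation then dehydropalladation) of 1-halo-1,4-dienes to 5-methylene-cyclopent-2-enones. The one ring formed (C1, C2, C3, C4, C5) closes in the 5-exo-trig mode. No stereocentre is created. CO insertion must precede olefin insertion, which is secured because direct Heck closure would be a strained 4-exo process and CO pressure makes acyl formation fast. The vinyl group is held cis to the acyl carbon across the ring C1=C2 bond, so the remote methylenes cannot compete. The C10 oxygen is silylated so that it cannot trap the acylpalladium as a butenolide, and no alcohol or unhindered amine is present. The hindered base also limits conjugate addition to the product.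

Step 16
Reactants: 21 4(15)-methylene dienone dimer
Product: 22 10-O-triethylsilyl ainsliadimer B
Conditions: PMe3 (20 mol%), H2O, THF, 0 °C → rt
Reagents that add atoms: water, O
Why: Phosphine-catalysed oxa-Michael addition of water to the exocyclic methylene of the cross-conjugated dienone, the most electrophilic and least hindered acceptor. C4 is set by enolate protonation and, being epimerisable next to the ketone, should settle with the hydroxymethyl group trans to C6.

Step 17
Reactants: 22 10-O-triethylsilyl ainsliadimer B
Product: 23 ainsliadimer B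
Conditions: HF·pyridine, pyridine, THF, 0 °C → rt
Reagents that add atoms: none
Why: Fluoride cleavage of the tertiary triethylsilyl ether under buffered, non-basic conditions, so that the β-hydroxy ketone is not exposed to retro-Michael elimination; no stereocentre is touched.

## Compound list

1 | dehydrocostus lactone | C=C3CC[C@H]1C(=C)CC[C@H]2C(=C)C(=O)O[C@@H]2[C@H]13 | starting material
2 | 3α-hydroxydehydrocostus lactone (3-epizaluzanin C) | C=C3[C@H](O)C[C@H]1C(=C)CC[C@H]2C(=C)C(=O)O[C@@H]2[C@H]13 | intermediate
3 | dehydrozaluzanin C (3-oxo-dehydrocostus lactone) | C=C3C(=O)C[C@H]1C(=C)CC[C@H]2C(=C)C(=O)O[C@@H]2[C@H]13 | intermediate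
4 | 3-trimethylsilyloxy-2,4(15)-diene from 3 (not isolated) | C=C3C(O[Si](C)(C)C)=C[C@H]1C(=C)CC[C@H]2C(=C)C(=O)O[C@@H]2[C@H]13 | intermediate
5 | 2α-hydroxydehydrozaluzanin C | C=C3C(=O)[C@H](O)[C@H]1C(=C)CC[C@H]2C(=C)C(=O)O[C@@H]2[C@H]13 | intermediate
6 | 2α-hydroxy-15-(phenylsulfonyl)-4,15-dihydrodehydrozaluzanin C (4β-H) | O=S(=O)(C[C@@H]3C(=O)[C@H](O)[C@H]1C(=C)CC[C@H]2C(=C)C(=O)O[C@@H]2[C@H]13)c1ccccc1 | intermediate
7 | seco acid-aldehyde: lactone-fused cycloheptane with C1 formyl (H-1α), C10 methylene and, on C5, CH(CO2H)CH2SO2Ph | O=C[C@H]1C(=C)CC[C@H]2C(=C)C(=O)O[C@@H]2[C@H]1[C@H](CS(=O)(=O)c1ccccc1)C(=O)O | intermediate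
8 | O-acyl thiohydroxamate ester of 7 (not isolated) | O=C[C@H]1C(=C)CC[C@H]2C(=C)C(=O)O[C@@H]2[C@H]1[C@H](CS(=O)(=O)c1ccccc1)C(=O)On1ccccc1=S | intermediate
9 | 3-nor-2,3-seco aldehyde: same core with C1 formyl, C5 vinyl (H-5α), C10 methylene | O=C[C@H]1C(=C)CC[C@H]2C(=C)C(=O)O[C@@H]2[C@H]1C=C | intermediate
10 | (E)-tert-butyldimethylsilyl dienol ether of 9 (C2=C1–C10=C14 diene) | CC(C)(C)[Si](C)(C)O/C=C1/C(=C)CC[C@H]2C(=C)C(=O)O[C@@H]2[C@H]1C=C | intermediate
11 | Diels–Alder adduct: spiro cyclohexene dimer, C1=C10 olefin, 2α-OTBS cis to C5' | C=C1C(=O)O[C@@H]2[C@@H](C=C)C3=C(CC[C@@]4([C@H]3O[Si](C)(C)C(C)(C)C)C(=O)C[C@H]5C(=C)CC[C@H]6C(=C)C(=O)O[C@@H]6[C@H]54)CC[C@@H]12 | intermediate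
12 | 1β,10β-epoxide of 11 (oxygen cis to C3' and to the C5 vinyl group) | C=C1C(=O)O[C@@H]2[C@@H](C=C)[C@@]3(O4)[C@]4(CC[C@@]5([C@H]3O[Si](C)(C)C(C)(C)C)C(=O)C[C@H]6C(=C)CC[C@H]7C(=C)C(=O)O[C@@H]7[C@H]65)CC[C@@H]12 | intermediate
13 | 1β,10β-epoxy 2α-alcohol | C=C1C(=O)O[C@@H]2[C@@H](C=C)[C@@]3(O4)[C@]4(CC[C@@]5([C@H]3O)C(=O)C[C@H]6C(=C)CC[C@H]7C(=C)C(=O)O[C@@H]7[C@H]65)CC[C@@H]12 | intermediate
14 | 1β,10β-epoxy C2 ketone | C=C1C(=O)O[C@@H]2[C@@H](C=C)[C@@]3(O4)[C@]4(CC[C@@]5(C3=O)C(=O)C[C@H]6C(=C)CC[C@H]7C(=C)C(=O)O[C@@H]7[C@H]65)CC[C@@H]12 | intermediate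
15 | 10β-hydroxy C2 ketone (1α-H) | C=C1C(=O)O[C@@H]2[C@@H](C=C)[C@@H]3[C@](O)(CC[C@@]4(C3=O)C(=O)C[C@H]5C(=C)CC[C@H]6C(=C)C(=O)O[C@@H]6[C@H]54)CC[C@@H]12 | intermediate
16 | 10-O-triethylsilyl C2 ketone | C=C1C(=O)O[C@@H]2[C@@H](C=C)[C@@H]3[C@](O[Si](CC)(CC)CC)(CC[C@@]4(C3=O)C(=O)C[C@H]5C(=C)CC[C@H]6C(=C)C(=O)O[C@@H]6[C@H]54)CC[C@@H]12 | intermediate
17 | C3' trimethylsilyl enol ether of 16 (not isolated) | C=C1C(=O)O[C@@H]2[C@@H](C=C)[C@@H]3[C@](O[Si](CC)(CC)CC)(CC[C@@]4(C3=O)C(O[Si](C)(C)C)=C[C@H]5C(=C)CC[C@H]6C(=C)C(=O)O[C@@H]6[C@H]54)CC[C@@H]12 | intermediate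
18 | C2 enol triflate, C3' trimethylsilyl enol ether (not isolated) | C=C1C(=O)O[C@@H]2[C@@H](C=C)C3=C(OS(=O)(=O)C(F)(F)F)[C@]4(CC[C@]3(O[Si](CC)(CC)CC)CC[C@@H]12)C(O[Si](C)(C)C)=C[C@H]1C(=C)CC[C@H]2C(=C)C(=O)O[C@@H]2[C@H]14 | intermediate
19 | C2 enol triflate with C5 vinyl group, 10-O-triethylsilyl (key-step precursor) | C=C1C(=O)O[C@@H]2[C@@H](C=C)C3=C(OS(=O)(=O)C(F)(F)F)[C@]4(CC[C@]3(O[Si](CC)(CC)CC)CC[C@@H]12)C(=O)C[C@H]1C(=C)CC[C@H]2C(=C)C(=O)O[C@@H]2[C@H]14 | intermediate
20 | carbon monoxide | [C-]#[O+] | starting material
21 | cross-conjugated 4(15)-methylene dienone dimer, 10-O-triethylsilyl | C=C1C(=O)O[C@@H]2[C@@H]3C4=C(C(=O)C3=C)[C@]3(CC[C@]4(O[Si](CC)(CC)CC)CC[C@@H]12)C(=O)C[C@H]1C(=C)CC[C@H]2C(=C)C(=O)O[C@@H]2[C@H]13 | intermediate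
22 | 10-O-triethylsilyl ainsliadimer B | C=C1C(=O)O[C@@H]2[C@@H]3C4=C(C(=O)[C@H]3CO)[C@]3(CC[C@]4(O[Si](CC)(CC)CC)CC[C@@H]12)C(=O)C[C@H]1C(=C)CC[C@H]2C(=C)C(=O)O[C@@H]2[C@H]13 | intermediate
23 | ainsliadimer B | C=C1C(=O)O[C@@H]2[C@@H]3C4=C(C(=O)[C@H]3CO)[C@]3(CC[C@]4(O)CC[C@@H]12)C(=O)C[C@H]1C(=C)CC[C@H]2C(=C)C(=O)O[C@@H]2[C@H]13 | target

## Step count and least certain steps

Total: 17 steps. Longest linear sequence: 17 steps (1 → 23; compound 3 is used twice, as the precursor of the diene and as the dienophile).

**Step 15 (key step).** Oxidative addition at the tetrasubstituted triflate flanked by two quaternary carbons may be slow, and under CO the acylpalladium may be trapped or the C15 alkylpalladium may insert a second CO before β-hydride elimination. Fallback, from 19 back to 21: split the cascade. Hydroxycarbonylation of 19 (Pd(OAc)2, dppf, CO, KOAc, wet DMSO) should give the dienoic acid F1. Oxalyl chloride with catalytic DMF converts it into the acid chloride F2. Pd(PPh3)4 with i-Pr2NEt then effects acylpalladation of the vinyl group and dehydropalladation without CO pressure, giving 21.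

**Step 6.** The C4 radical may be captured at sulfur of the thiohydroxamate before it expels the sulfonyl radical, or sulfinate may be lost by elimination toward the acrylate. Fallback, from 5 back to 9: a pericyclic route. Phosphine-catalysed hydration of 5 gives the 2α,15-diol ketone F3, periodate cleavage gives the β-hydroxy acid-aldehyde F4, benzenesulfonyl chloride in pyridine closes the β-lactone F5, and brief thermolysis (about 150 °C, dilute) extrudes CO2 to give 9. The temperature is the weak point of this fallback.

**Step 8.** Exo selectivity may be poor or the diene may react on its other face, which would give the C2 epimer; reaction at a lactone methylene is a lesser risk. Fallback, from 10 and 3 back to 14: the C2-epimeric adduct F6 is taken on by hydroxyl direction instead of steric control. Buffered fluoride gives the 2β-allylic alcohol F7, VO(acac)2 with t-BuOOH delivers oxygen syn to the hydroxyl and gives the 1β,10β-epoxy alcohol F8, and Dess–Martin oxidation converges on 14.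

**Step 9.** Facial selectivity may be eroded by the C5 vinyl group on the face that must be attacked, or the C10'=C14' olefin may also be epoxidised. Fallback, from 11 back to 12: invert the facial sense through a halohydrin. N-Bromosuccinimide in wet acetone forms the bromonium ion on the face the peracid prefers, water opens it anti at C10 to the bromohydrin F9 (1α-bromo, 10β-hydroxy), and K2CO3 in acetone closes the β-epoxide 12.

**Step 14.** Deprotonation of the hindered H-1 may be incomplete, the C10 silyloxy group may be lost by β-elimination from the enolate, or the amide base may add to a methylene lactone. Fallback, from 14 back to 19: make the C1=C2 enolate reductively instead of by deprotonation. SmI2 in THF without a proton source, followed by Et3SiOTf and Et3N, should silylate both the samarium enolate and the C10 alkoxide, giving the bis-silyl compound F10. CsF with PhNTf2 in dimethoxyethane then exchanges the enol silyl ether for the triflate, giving 19.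

**Step 16.** Water may add reversibly or also to a lactone methylene, and the phosphonium enolate may start oligomerisation of the dienone. Fallback, from 21 back to 22: add a removable alcohol instead of water. Phosphine-catalysed addition of 4-methoxybenzyl alcohol gives the C15 ether F11, and DDQ in wet CH2Cl2 releases 22.

## Further compounds

F1 | step 15 | C2 carboxylic acid from 19 (dienoic acid, 10-O-triethylsilyl) | C=C1C(=O)O[C@@H]2[C@@H](C=C)C3=C(C(=O)O)[C@]4(CC[C@]3(O[Si](CC)(CC)CC)CC[C@@H]12)C(=O)C[C@H]1C(=C)CC[C@H]2C(=C)C(=O)O[C@@H]2[C@H]14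
F2 | step 15 | acid chloride of F1 | C=C1C(=O)O[C@@H]2[C@@H](C=C)C3=C(C(=O)Cl)[C@]4(CC[C@]3(O[Si](CC)(CC)CC)CC[C@@H]12)C(=O)C[C@H]1C(=C)CC[C@H]2C(=C)C(=O)O[C@@H]2[C@H]14
F3 | step 6 | 2α,15-dihydroxy-4,15-dihydrodehydrozaluzanin C (4β-H) | OC[C@@H]3C(=O)[C@H](O)[C@H]1C(=C)CC[C@H]2C(=C)C(=O)O[C@@H]2[C@H]13
F4 | step 6 | β-hydroxy acid-aldehyde (C1 formyl; C5 bearing CH(CO2H)CH2OH) | O=C[C@H]1C(=C)CC[C@H]2C(=C)C(=O)O[C@@H]2[C@H]1[C@H](CO)C(=O)O
F5 | step 6 | β-lactone of F4 (oxetan-2-one on C5) | O=C[C@H]1C(=C)CC[C@H]2C(=C)C(=O)O[C@@H]2[C@H]1[C@@H]1COC1=O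
F6 | step 8 | C2-epimeric Diels–Alder adduct (2β-OTBS, cis to C3') | C=C1C(=O)O[C@@H]2[C@@H](C=C)C3=C(CC[C@@]4([C@@H]3O[Si](C)(C)C(C)(C)C)C(=O)C[C@H]5C(=C)CC[C@H]6C(=C)C(=O)O[C@@H]6[C@H]54)CC[C@@H]12
F7 | step 8 | 2β-allylic alcohol from F6 | C=C1C(=O)O[C@@H]2[C@@H](C=C)C3=C(CC[C@@]4([C@@H]3O)C(=O)C[C@H]5C(=C)CC[C@H]6C(=C)C(=O)O[C@@H]6[C@H]54)CC[C@@H]12
F8 | step 8 | 1β,10β-epoxy 2β-alcohol | C=C1C(=O)O[C@@H]2[C@@H](C=C)[C@@]3(O4)[C@]4(CC[C@@]5([C@@H]3O)C(=O)C[C@H]6C(=C)CC[C@H]7C(=C)C(=O)O[C@@H]7[C@H]65)CC[C@@H]12
F9 | step 9 | 1α-bromo-10β-hydroxy bromohydrin of 11 | C=C1C(=O)O[C@@H]2[C@@H](C=C)[C@]3(Br)[C@](O)(CC[C@@]4([C@H]3O[Si](C)(C)C(C)(C)C)C(=O)C[C@H]5C(=C)CC[C@H]6C(=C)C(=O)O[C@@H]6[C@H]54)CC[C@@H]12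
F10 | step 14 | C2 triethylsilyl enol ether, 10-O-triethylsilyl | C=C1C(=O)O[C@@H]2[C@@H](C=C)C3=C(O[Si](CC)(CC)CC)[C@]4(CC[C@]3(O[Si](CC)(CC)CC)CC[C@@H]12)C(=O)C[C@H]1C(=C)CC[C@H]2C(=C)C(=O)O[C@@H]2[C@H]14
F11 | step 16 | 15-O-(4-methoxybenzyl)-10-O-triethylsilyl ainsliadimer B | C=C1C(=O)O[C@@H]2[C@@H]3C4=C(C(=O)[C@H]3COCc3ccc(OC)cc3)[C@]3(CC[C@]4(O[Si](CC)(CC)CC)CC[C@@H]12)C(=O)C[C@H]1C(=C)CC[C@H]2C(=C)C(=O)O[C@@H]2[C@H]13
A1 | alternative 1 | cyclopenta-fused 2-methylfuran ethylene ketal | Cc1occ2CC3(Cc12)OCCO3
A2 | alternative 1 | 1,1,3,3-tetrabromoacetone | O=C(C(Br)Br)C(Br)Br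
A3 | alternative 1 | oxygen-bridged cycloheptenone fused to the ketal cyclopentene | C[C@]12CC(=O)C[C@H](O1)C1=C2CC2(C1)OCCO2
A4 | alternative 2 | open-chain vinyl bromide on the spiro cyclopentenone (tris-silyl ether) | C=C1C(=O)O[C@@H]2[C@@H]3C4=C(C(=O)[C@H]3CO[Si](C)(C)C(C)(C)C)[C@]3(CC[C@]4(O)CC[C@@H]12)C(=O)C=C[C@H]3[C@@H](O[Si](C)(C)C(C)(C)C)[C@@H](CCC(Br)=C)C(=C)CO[Si](C)(C)C(C)(C)C
A5 | alternative 2 | cyclised dimer with half B as 2-methylene-1,4-diol bis-silyl ether | C=C1C(=O)O[C@@H]2[C@@H]3C4=C(C(=O)[C@H]3CO[Si](C)(C)C(C)(C)C)[C@]3(CC[C@]4(O)CC[C@@H]12)C(=O)C[C@H]1C(=C)CC[C@@H](C(=C)CO[Si](C)(C)C(C)(C)C)[C@H](O[Si](C)(C)C(C)(C)C)[C@H]13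
A6 | alternative 3 | cyclohexenyl alkylidene β-keto ester (alkylidene geometry not fixed) | COC(=O)C(=CCOCc1ccc(OC)cc1)C(=O)C2=C[C@@](OC(C)=O)(CCCO[Si](C)(C)C(C)(C)C)CC[C@]23C(=O)C[C@H]4C(=C)CC[C@H]5C(=C)C(=O)O[C@@H]5[C@H]43
A7 | alternative 3 | spiro-fused cyclopentenone β-keto ester | COC(=O)[C@@H]1C(=O)C2=C([C@H]1COCc1ccc(OC)cc1)[C@@](OC(C)=O)(CCCO[Si](C)(C)C(C)(C)C)CC[C@]23C(=O)C[C@H]4C(=C)CC[C@H]5C(=C)C(=O)O[C@@H]5[C@H]43
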